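**Retrosynthetic overview**

- The strategy rests on the Z-trisubstituted C4=C5 alkene of the ten-membered carbocycle (C1–C10), which lies between the allylic oxygens at C3 and C6. It is cut last by ring-closing metathesis: target 27 ⇐ 3-alcohol 26 ⇐ diene 25 (C6 vinyl, C3 isopropenyl carbinol).
- 25 ⇐ C8 acylation of lactone alcohol 17 with (2S,3S)-epoxyangelic acid 21 and reagent-controlled epoxidation of the E-C1=C10 alkene.
- The γ-lactone (first ring) ⇐ erythro epoxy alcohol 14: a C6-O-tethered phosphonoacetate opens the oxirane at C7 with inversion, then olefination with formaldehyde. 14 ⇐ asymmetric epoxidation of dienol 13.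
- 13 ⇐ copper-mediated C8–C9 coupling of allylic bromide 7 with (R)-pent-1-en-4-yn-3-ol 11, then trans-reduction. 7 ⇐ asymmetric allylation of methacrolein (C3) and cross-metathesis with methacrolein (E-C1=C10).
- Ring order: 7,8-oxirane → γ-lactone → 1,10-oxirane → ten-membered carbocycle.

Key step: step 20

Remark on the chemistry: germacrane numbering (C1–C13) is used for locants; the reagent antipodes are assigned from the accepted facial models (dIpc2B-allyl attacks the Si face of the aldehyde; D-(−)-tartrate gives (2R,3R)-epoxides from E-allylic alcohols; the D-fructose-derived ketone gives (R,R)-epoxides from trans and trisubstituted alkenes).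

**Route**

Step 1
Reactants: 1 methacrolein
Product: 3 (3S)-2-methylhexa-1,5-dien-3-ol, via diisopinocampheylborinate ester 2 (not isolated)
Conditions: (−)-Ipc2BOMe, allylMgBr, Et2O, −78 °C → rt; then 1, −78 °C; then NaOH, H2O2
Reagents that add atoms: allylmagnesium bromide, C=CC[Mg]Br
Why: Brown asymmetric allylboration through a chair transition state, in which the reagent from (−)-Ipc2BOMe should add to the Si face of the enal and set C3 as S.

Step 2
Reactants: 3 (3S)-2-methylhexa-1,5-dien-3-ol
Product: 4 tert-butyl(dimethyl){[(3S)-2-methylhexa-1,5-dien-3-yl]oxy}silane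
Conditions: TBSCl, imidazole, DMF, rt
Reagents that add atoms: tert-butyldimethylsilyl chloride, CC(C)(C)[Si](C)(C)Cl
Why: Standard silylation of a secondary allylic alcohol, which masks C3–OH through the hydride, base and epoxidation steps that follow.

Step 3
Reactants: 4 TBS ether; 1 methacrolein (5 equiv)
Product: 5 (2E,5S)-5-[(tert-butyldimethylsilyl)oxy]-2,6-dimethylhepta-2,6-dienal
Conditions: Hoveyda–Grubbs II (5 mol%), CH2Cl2, 40 °C
Reagents that add atoms: none
Why: Olefin cross-metathesis of the monosubstituted alkene with methacrolein should give the E-2-methyl enal (the future E-C1=C10 alkene) under thermodynamic control, the hindered isopropenyl group staying out.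

Step 4
Reactants: 5 enal
Product: 6 (2E,5S)-5-[(tert-butyldimethylsilyl)oxy]-2,6-dimethylhepta-2,6-dien-1-ol
Conditions: DIBAL-H, CH2Cl2, −78 °C; Rochelle salt
Reagents that add atoms: none
Why: 1,2-Reduction of an enal by DIBAL-H gives the allylic alcohol without touching the alkene geometry or the silyl ether.

Step 5
Reactants: 6 allylic alcohol
Product: 7 {[(3S,5E)-7-bromo-2,6-dimethylhepta-1,5-dien-3-yl]oxy}(tert-butyl)dimethylsilane
Conditions: CBr4, PPh3, CH2Cl2, 0 °C
Reagents that add atoms: carbon tetrabromide, BrC(Br)(Br)Br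
Why: Appel bromination of a primary allylic alcohol proceeds by SN2 at the primary carbon, so the E alkene is kept.

Step 6
Reactants: 8 acrolein
Product: 9 rac-5-(trimethylsilyl)pent-1-en-4-yn-3-ol
Conditions: ethynyltrimethylsilane, n-BuLi, THF, −78 °C; then 8; NH4Cl
Reagents that add atoms: ethynyltrimethylsilane, C#C[Si](C)(C)C
Why: 1,2-Addition of a lithium acetylide to an enal at low temperature is reliable and gives the racemic C6 carbinol.

Step 7
Reactants: 9 rac-5-(trimethylsilyl)pent-1-en-4-yn-3-ol
Product: 10 (3R)-5-(trimethylsilyl)pent-1-en-4-yn-3-yl acetate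
Conditions: Amano lipase PS, vinyl acetate, MTBE, 30 °C, to about 50% conversion; unreacted (S)-alcohol removed
Reagents that add atoms: vinyl acetate, CC(=O)OC=C
Why: Lipase-catalysed kinetic resolution by irreversible transesterification, in which the empirical size rule (long silylethynyl arm as large group, vinyl as medium) predicts acetylation of the R enantiomer; any residual S material is rejected again in step 11.

Step 8
Reactants: 10 (R)-acetate
Product: 11 (3R)-pent-1-en-4-yn-3-ol
Conditions: K2CO3, MeOH, 0 °C → rt; used as a solution (volatile)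
Reagents that add atoms: none
Why: Methanolysis removes the acetate and the C-silyl group in one operation without touching the stereocentre.

Step 9
Reactants: 7 allylic bromide; 11 (3R)-pent-1-en-4-yn-3-ol
Product: 12 (3R,7E,10S)-10-[(tert-butyldimethylsilyl)oxy]-7,11-dimethyldodeca-1,7,11-trien-4-yn-3-ol
Conditions: CuI (10 mol%), K2CO3, n-Bu4NI (10 mol%), DMF, rt
Reagents that add atoms: none
Why: Copper-acetylide allylic substitution (Jeffery-type 1,4-enyne synthesis) tolerates the free propargylic alcohol and should join C8 to the primary C9 terminus with retention of the E alkene.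

Step 10
Reactants: 12 enynol
Product: 13 (3R,4E,7E,10S)-10-[(tert-butyldimethylsilyl)oxy]-7,11-dimethyldodeca-1,4,7,11-tetraen-3-ol
Conditions: Red-Al, THF, 0 °C → rt
Reagents that add atoms: none
Why: Alkoxide-directed trans-hydroalumination of the propargylic alcohol followed by protonolysis gives the E-allylic alcohol (C7=C8) and leaves isolated alkenes and the silyl ether alone.

Step 11
Reactants: 13 dienol
Product: 14 (1R)-1-[(2R,3R)-3-{(2E,5S)-5-[(tert-butyldimethylsilyl)oxy]-2,6-dimethylhepta-2,6-dien-1-yl}oxiran-2-yl]prop-2-en-1-ol (erythro)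
Conditions: Ti(OiPr)4 (10 mol%), D-(−)-DIPT (12 mol%), t-BuOOH, 4 Å MS, CH2Cl2, −20 °C
Reagents that add atoms: tert-butyl hydroperoxide, CC(C)(C)OO
Why: Sharpless asymmetric epoxidation in the matched sense for the (R)-carbinol, which should epoxidise only the E-disubstituted allylic alkene (the vinyl group is the slow, mismatched partner; remote alkenes are not bound to titanium) and set C7 and C8 as the erythro epoxy alcohol.

Step 12
Reactants: 14 epoxy alcohol
Product: 15 (1R)-1-[(2S,3R)-3-{(2E,5S)-5-[(tert-butyldimethylsilyl)oxy]-2,6-dimethylhepta-2,6-dien-1-yl}oxiran-2-yl]prop-2-en-1-yl (diethoxyphosphoryl)acetate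
Conditions: (EtO)2P(O)CH2CO2H, DCC, DMAP (cat.), CH2Cl2, 0 °C → rt
Reagents that add atoms: (diethoxyphosphoryl)acetic acid, CCOP(=O)(CC(=O)O)OCC
Why: Steglich esterification of the secondary alcohol under neutral conditions keeps the oxirane intact and places the C11–C12 unit on O6.

Step 13
Reactants: 15 phosphonoacetate
Product: 17 (4R,5R)-5-ethenyl-4-[(1R,3E,6S)-6-[(tert-butyldimethylsilyl)oxy]-1-hydroxy-3,7-dimethylocta-3,7-dien-1-yl]-3-methylideneoxolan-2-one, via phosphono lactone 16 (not isolated)
Conditions: KOtBu, THF, 0 → 45 °C; then (CH2O)n, rt; NH4Cl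
Reagents that add atoms: formaldehyde (as paraformaldehyde), C=O
Why: Intramolecular 5-exo-tet alkylation of the phosphonate-stabilised ester carbanion by the oxirane (the tethered counterpart of the known phosphonoacetate–epoxide lactone synthesis and of telescoped intramolecular Michael/olefination sequences) forms C7–C11 with inversion at C7 and keeps the C8 oxygen, which makes the trans lactone with 8R, and Horner–Wadsworth–Emmons olefination of the resulting carbanion with formaldehyde installs the 11(13)-methylene group.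

Step 14
Reactants: 18 angelic acid
Product: 19 (2Z)-2-methylbut-2-en-1-ol
Conditions: LiAlH4, Et2O, 0 °C → rt
Reagents that add atoms: none
Why: Hydride reduction of the unsaturated acid to the allylic alcohol should proceed without Z/E isomerisation under these non-acidic, low-temperature conditions.

Step 15
Reactants: 19 (2Z)-2-methylbut-2-en-1-ol
Product: 20 [(2R,3S)-2,3-dimethyloxiran-2-yl]methanol
Conditions: Ti(OiPr)4 (5 mol%), D-(−)-DIPT (7 mol%), t-BuOOH, 4 Å MS, CH2Cl2, −20 °C
Reagents that add atoms: tert-butyl hydroperoxide, CC(C)(C)OO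
Why: Catalytic Sharpless asymmetric epoxidation of a trisubstituted primary allylic alcohol, in which D-(−)-tartrate selects the face that leads to the (2S,3S) acid and the cis relation of the C3 methyl and C1 is kept.

Step 16
Reactants: 20 epoxy alcohol
Product: 21 (2S,3S)-2,3-dimethyloxirane-2-carboxylic acid
Conditions: RuCl3·xH2O (2 mol%), NaIO4, CCl4/MeCN/H2O, rt
Reagents that add atoms: sodium periodate, [Na+].[O-]I(=O)(=O)=O; water, O
Why: Ruthenium tetroxide oxidation takes primary epoxy alcohols to glycidic acids without opening the oxirane, and no stereocentre is affected.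

Step 17
Reactants: 17 lactone alcohol; 21 (2S,3S)-epoxyangelic acid
Product: 23 (1R,3E,6S)-6-[(tert-butyldimethylsilyl)oxy]-1-[(2R,3R)-2-ethenyl-4-methylidene-5-oxooxolan-3-yl]-3,7-dimethylocta-3,7-dien-1-yl (2S,3S)-2,3-dimethyloxirane-2-carboxylate, via mixed anhydride 22 (not isolated)
Conditions: 21, 2,4,6-trichlorobenzoyl chloride, Et3N, THF, rt; then 17, DMAP, toluene, rt → 40 °C
Reagents that add atoms: none
Why: Yamaguchi esterification is the method of choice for a hindered secondary alcohol and an α-quaternary acid that cannot epimerise, and acylating O8 also removes the risk of translactonisation.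

Step 18
Reactants: 23 triene ester
Product: 24 (1R)-2-[(2R,3R)-3-{(2S)-2-[(tert-butyldimethylsilyl)oxy]-3-methylbut-3-en-1-yl}-2-methyloxiran-2-yl]-1-[(2R,3R)-2-ethenyl-4-methylidene-5-oxooxolan-3-yl]ethyl (2S,3S)-2,3-dimethyloxirane-2-carboxylate
Conditions: D-fructose-derived Shi ketone (30 mol%), Oxone, K2CO3, n-Bu4NHSO4, Na2B4O7/EDTA buffer, MeCN–DMM–H2O, 0 °C
Reagents that add atoms: potassium peroxymonosulfate (Oxone), [K+].[O-]S(=O)(=O)OO
Why: Shi epoxidation by the chiral dioxirane through a spiro transition state should take the most electron-rich, trisubstituted E-C1=C10 alkene (vinyl, isopropenyl and the acrylate-type methylene react far more slowly) and set 1R,10R by reagent control.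

Step 19
Reactants: 24 silyl ether
Product: 25 (1R)-1-[(2R,3R)-2-ethenyl-4-methylidene-5-oxooxolan-3-yl]-2-{(2R,3R)-3-[(2S)-2-hydroxy-3-methylbut-3-en-1-yl]-2-methyloxiran-2-yl}ethyl (2S,3S)-2,3-dimethyloxirane-2-carboxylate
Conditions: HF·pyridine, pyridine, THF, 0 °C → rt
Reagents that add atoms: none
Why: Pyridine-buffered HF desilylation frees the C3 alcohol under conditions that trisubstituted oxiranes, esters and the methylene lactone are expected to tolerate.

Step 20
Reactants: 25 diene
Product: 26 (1R,3S,4Z,6R,7R,8R,10R)-1,10-epoxy-3-hydroxy-8-{[(2S,3S)-2,3-dimethyloxirane-2-carbonyl]oxy}germacra-4,11(13)-dien-12,6-olide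
Conditions: Hoveyda–Grubbs II (15 mol%, two portions), 1,4-benzoquinone (20 mol%), toluene (1 mM), 80 °C
Reagents that add atoms: none
Why: The ruthenium alkylidene loads onto the monosubstituted C6 vinyl group, the resulting C5 carbene adds [2+2] to the 1,1-disubstituted isopropenyl alkene at C4, and cycloreversion releases ethylene and forms C4=C5. The closest known reaction type is ring-closing diene metathesis to ten-membered carbocycles and lactones that carry a trisubstituted alkene, including germacranolide frameworks closed beside a methylene lactone. The one ring closed is the ten-membered carbocycle C1–C10, formed by ring-closing metathesis of two terminal alkenes with both new alkene carbons inside the ring. No stereocentre is created; the step must give the Z alkene, and in a ten-membered ring that already holds the trans 1,10-oxirane and the trans-fused lactone the ring-cis alkene is the less strained product towards which reversible metathesis should funnel. Cyclisation must beat dimerisation at the vinyl terminus, which is secured by 1 mM dilution and by the two turn elements (oxirane and lactone), while the free C3 hydroxyl assists the catalyst at the hindered isopropenyl group. The electron-poor 11(13)-methylene group is a poor metathesis partner and should remain a spectator.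

Step 21
Reactants: 26 3-alcohol
Product: 27 target, (1R,3S,4Z,6R,7R,8R,10R)-1,10-epoxy-3-(3-methylbutanoyloxy)-8-{[(2S,3S)-2,3-dimethyloxirane-2-carbonyl]oxy}germacra-4,11(13)-dien-12,6-olide
Conditions: (i-PrCH2CO)2O, DMAP (cat.), pyridine, CH2Cl2, 0 °C → rt
Reagents that add atoms: 3-methylbutanoic anhydride, CC(C)CC(=O)OC(=O)CC(C)C
Why: DMAP-catalysed acylation of the secondary allylic alcohol is mild enough for the oxiranes and the methylene lactone and does not affect any stereocentre.

**Compound list**

1 | methacrolein | CC(=C)C=O | starting material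
2 | (3S)-2-methylhexa-1,5-dien-3-yl diisopinocampheylborinate (not isolated) | C=CC[C@H](OB([C@@H]1C[C@@H]2C[C@@H](C2(C)C)[C@H]1C)[C@@H]1C[C@@H]2C[C@@H](C2(C)C)[C@H]1C)C(C)=C | intermediate
3 | (3S)-2-methylhexa-1,5-dien-3-ol | C=CC[C@H](O)C(C)=C | intermediate
4 | tert-butyl(dimethyl){[(3S)-2-methylhexa-1,5-dien-3-yl]oxy}silane | C=CC[C@H](O[Si](C)(C)C(C)(C)C)C(C)=C | intermediate
5 | (2E,5S)-5-[(tert-butyldimethylsilyl)oxy]-2,6-dimethylhepta-2,6-dienal | O=C/C(C)=C/C[C@H](O[Si](C)(C)C(C)(C)C)C(C)=C | intermediate
6 | (2E,5S)-5-[(tert-butyldimethylsilyl)oxy]-2,6-dimethylhepta-2,6-dien-1-ol | OC/C(C)=C/C[C@H](O[Si](C)(C)C(C)(C)C)C(C)=C | intermediate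
7 | {[(3S,5E)-7-bromo-2,6-dimethylhepta-1,5-dien-3-yl]oxy}(tert-butyl)dimethylsilane | BrC/C(C)=C/C[C@H](O[Si](C)(C)C(C)(C)C)C(C)=C | intermediate
8 | acrolein | C=CC=O | starting material
9 | rac-5-(trimethylsilyl)pent-1-en-4-yn-3-ol | C=CC(O)C#C[Si](C)(C)C | intermediate
10 | (3R)-5-(trimethylsilyl)pent-1-en-4-yn-3-yl acetate | C=C[C@@H](OC(C)=O)C#C[Si](C)(C)C | intermediate
11 | (3R)-pent-1-en-4-yn-3-ol | C=C[C@@H](O)C#C | intermediate
12 | (3R,7E,10S)-10-[(tert-butyldimethylsilyl)oxy]-7,11-dimethyldodeca-1,7,11-trien-4-yn-3-ol | C=C[C@@H](O)C#CC/C(C)=C/C[C@H](O[Si](C)(C)C(C)(C)C)C(C)=C | intermediate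
13 | (3R,4E,7E,10S)-10-[(tert-butyldimethylsilyl)oxy]-7,11-dimethyldodeca-1,4,7,11-tetraen-3-ol | C=C[C@@H](O)/C=C/C/C(C)=C/C[C@H](O[Si](C)(C)C(C)(C)C)C(C)=C | intermediate
14 | erythro epoxy alcohol, (1R)-1-[(2R,3R)-3-{(2E,5S)-5-(TBSO)-2,6-dimethylhepta-2,6-dien-1-yl}oxiran-2-yl]prop-2-en-1-ol | C=C[C@@H](O)[C@H]1O[C@@H]1C/C(C)=C/C[C@H](O[Si](C)(C)C(C)(C)C)C(C)=C | intermediate
15 | (diethoxyphosphoryl)acetate of 14 | C=C[C@@H](OC(=O)CP(=O)(OCC)OCC)[C@H]1O[C@@H]1C/C(C)=C/C[C@H](O[Si](C)(C)C(C)(C)C)C(C)=C | intermediate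
16 | diethyl {(4R,5R)-5-ethenyl-4-[(1R,3E,6S)-6-(TBSO)-1-hydroxy-3,7-dimethylocta-3,7-dien-1-yl]-2-oxooxolan-3-yl}phosphonate (C11 epimers, as potassium salt; not isolated) | CCOP(=O)(OCC)C1C(=O)O[C@H](C=C)[C@H]1[C@H](O)C/C(C)=C/C[C@H](O[Si](C)(C)C(C)(C)C)C(C)=C | intermediate
17 | (4R,5R)-5-ethenyl-4-[(1R,3E,6S)-6-(TBSO)-1-hydroxy-3,7-dimethylocta-3,7-dien-1-yl]-3-methylideneoxolan-2-one | C=C1C(=O)O[C@H](C=C)[C@H]1[C@H](O)C/C(C)=C/C[C@H](O[Si](C)(C)C(C)(C)C)C(C)=C | intermediate
18 | angelic acid | C/C=C(/C)C(=O)O | starting material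
19 | (2Z)-2-methylbut-2-en-1-ol | C/C=C(/C)CO | intermediate
20 | [(2R,3S)-2,3-dimethyloxiran-2-yl]methanol | OC[C@@]1(C)O[C@H]1C | intermediate
21 | (2S,3S)-2,3-dimethyloxirane-2-carboxylic acid | OC(=O)[C@@]1(C)O[C@H]1C | intermediate
22 | (2S,3S)-2,3-dimethyloxirane-2-carboxylic 2,4,6-trichlorobenzoic anhydride (not isolated) | O=C(OC(=O)[C@@]1(C)O[C@H]1C)c1c(Cl)cc(Cl)cc1Cl | intermediate
23 | C8 epoxyangelate of 17 | C=C1C(=O)O[C@H](C=C)[C@H]1[C@H](OC(=O)[C@@]2(C)O[C@H]2C)C/C(C)=C/C[C@H](O[Si](C)(C)C(C)(C)C)C(C)=C | intermediate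
24 | (1R,10R)-1,10-epoxide of 23 | C=C1C(=O)O[C@H](C=C)[C@H]1[C@H](OC(=O)[C@@]2(C)O[C@H]2C)C[C@@]3(C)O[C@@H]3C[C@H](O[Si](C)(C)C(C)(C)C)C(C)=C | intermediate
25 | metathesis precursor (free 3-OH) | C=C1C(=O)O[C@H](C=C)[C@H]1[C@H](OC(=O)[C@@]2(C)O[C@H]2C)C[C@@]3(C)O[C@@H]3C[C@H](O)C(C)=C | intermediate
26 | 3-O-deacyl target | C=C1C(=O)O[C@@H]2/C=C(/C)[C@@H](O)C[C@H]3O[C@]3(C)C[C@@H](OC(=O)[C@@]3(C)O[C@H]3C)[C@@H]12 | intermediate
27 | CNP0167461.1 | C=C1C(=O)O[C@@H]2/C=C(/C)[C@@H](OC(=O)CC(C)C)C[C@H]3O[C@]3(C)C[C@@H](OC(=O)[C@@]3(C)O[C@H]3C)[C@@H]12 | target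

**Step count**

Total: 21 steps. Longest linear sequence: 15 steps (1–5, 9–13, 17–21) from methacrolein.

**Steps most likely to fail**

1. Step 20 (ring-closing metathesis). Intermolecular metathesis at the vinyl terminus could outrun closure onto the hindered isopropenyl group, or ruthenium hydride could isomerise the allylic alcohol. Fallback: the order of ring closure and epoxidation is reversed, so that the E-C1=C10 alkene and not the oxirane is the turn element during closure. It sets out from 23. Buffered HF·pyridine should give the trienol F1. Ring-closing metathesis under the step 20 conditions should give the (1(10)E,4Z)-dienolide F2. Isovalerylation as in step 21 should give the 3-isovalerate F3, in which C4=C5 is deactivated by two allylic acyloxy groups. Shi epoxidation of the remaining electron-rich C1=C10 alkene (D-fructose-derived ketone, exposed face of the macrocycle) then returns to the route at target 27.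

2. Step 13 (tethered epoxide opening and olefination). The phosphonate carbanion could react through oxygen or at C8 (6-endo), or the liberated C8 alkoxide could attack the lactone carbonyl or the new methylene group. Fallback: a more nucleophilic carboxylate–enolate dianion does the ring closure and the methylene group is introduced by decarboxylative Mannich olefination. It sets out from 14. Warming with Meldrum's acid (toluene, 80 °C) should give the hydrogen malonate F4. Double deprotonation (LiHMDS, 2.2 equiv, THF, −78 → 0 °C) should close the lactone by the same 5-exo opening at C7 and give the α-carboxy lactone F5. Aqueous formaldehyde and diethylamine, then NaOAc/AcOH, should bring about decarboxylative methylenation and return to the route at 17.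

3. Step 18 (late Shi epoxidation). Chemoselectivity among four alkenes could be lost (isopropenyl epoxidation), or the methylene lactone could degrade in the buffered peroxide medium. Fallback: the oxirane is installed before any acrylate unit exists. It sets out from 14. Shi epoxidation under the step 18 conditions should give the diepoxy alcohol F6. Esterification as in step 12 should give the phosphonoacetate F7. Base closure as in step 13 should proceed through the phosphono lactone F8 (not isolated) to the epoxy lactone alcohol F9. Yamaguchi esterification with 21 (through 22) then returns to the route at 24.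

**Further compounds**

F1 | step 20 | 3-hydroxy trienolide (desilylated 23) | C=C1C(=O)O[C@H](C=C)[C@H]1[C@H](OC(=O)[C@@]2(C)O[C@H]2C)C/C(C)=C/C[C@H](O)C(C)=C
F2 | step 20 | (1(10)E,4Z)-3-hydroxy-8-epoxyangeloyloxygermacra-1(10),4,11(13)-trien-12,6-olide | C=C1C(=O)O[C@@H]2/C=C(/C)[C@@H](O)C/C=C(C)/C[C@@H](OC(=O)[C@@]3(C)O[C@H]3C)[C@@H]12
F3 | step 20 | 3-isovalerate of F2 | C=C1C(=O)O[C@@H]2/C=C(/C)[C@@H](OC(=O)CC(C)C)C/C=C(C)/C[C@@H](OC(=O)[C@@]3(C)O[C@H]3C)[C@@H]12
F4 | step 13 | hydrogen malonate of 14 | C=C[C@@H](OC(=O)CC(=O)O)[C@H]1O[C@@H]1C/C(C)=C/C[C@H](O[Si](C)(C)C(C)(C)C)C(C)=C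
F5 | step 13 | α-carboxy lactone (C11 epimers) | OC(=O)C1C(=O)O[C@H](C=C)[C@H]1[C@H](O)C/C(C)=C/C[C@H](O[Si](C)(C)C(C)(C)C)C(C)=C
F6 | step 18 | (1R,10R)-1,10-epoxide of 14 (diepoxy alcohol) | C=C[C@@H](O)[C@H]1O[C@@H]1C[C@@]2(C)O[C@@H]2C[C@H](O[Si](C)(C)C(C)(C)C)C(C)=C
F7 | step 18 | (diethoxyphosphoryl)acetate of F6 | C=C[C@@H](OC(=O)CP(=O)(OCC)OCC)[C@H]1O[C@@H]1C[C@@]2(C)O[C@@H]2C[C@H](O[Si](C)(C)C(C)(C)C)C(C)=C
F8 | step 18 | 1,10-epoxy phosphono lactone (not isolated) | CCOP(=O)(OCC)C1C(=O)O[C@H](C=C)[C@H]1[C@H](O)C[C@@]2(C)O[C@@H]2C[C@H](O[Si](C)(C)C(C)(C)C)C(C)=C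
F9 | step 18 | 1,10-epoxy methylene lactone alcohol | C=C1C(=O)O[C@H](C=C)[C@H]1[C@H](O)C[C@@]2(C)O[C@@H]2C[C@H](O[Si](C)(C)C(C)(C)C)C(C)=C
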